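**Retrosynthetic overview**
1. Target 30 ⇐ C8 angeloylation and desilylation of the cis-fused macrocyclic lactone 25.
2. 25 ⇐ one new chromium-catalysed, ligand-controlled allylation–lactonisation of the open-chain bromo-enal 23: the C6–C7 bond closes the ten-membered carbocycle first, then the γ-lactone closes; C6 and C7 are set here.
3. 23 ⇐ (Z)-enal 14 + methyl propiolate (C8 by Zn–ProPhenol alkynylation), trans-hydroalumination/iodination, then double Stille hydroxymethylation (C6 and C13).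
4. 14 ⇐ bromo/iodo diene-diol 11 ⇐ boron aldol of (Z)-bromo-enone 8 with (Z)-iodo-enal 4, then 1,3-anti reduction (C1, C3).
5. 4 and 8 ⇐ copper-catalysed anti-carbomagnesiation of propargyl alcohol and but-3-yn-2-ol; this fixes both Z trisubstituted alkenes.

Assumption: locants follow germacrane numbering (ring C1(OH)–C2–C3(OH)–C4(Me)=C5–C6(O)–C7–C8(OAng)–C9=C10(Me); C11 lactone α-carbon, C12 carbonyl, C13 exocyclic CH2), TBS = tert-butyldimethylsilyl, TES = triethylsilyl, and the quoted senses of induction of the chiral reagents in steps 5 and 9 are by analogy, the antipodal reagent being used if an assay shows the opposite sense; the sense of induction in step 15 is assigned by assay.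

**Step 1**
Reactants: 1 prop-2-yn-1-ol
Product: 3 (Z)-3-iodo-2-methylprop-2-en-1-ol, via cyclic alkenylmagnesium alkoxide 2 (not isolated)
Conditions: MeMgBr (2.5 equiv), CuI (10 mol%), THF, −10 → 23 °C; then I2, −10 °C
Reagents that add atoms: methylmagnesium bromide C[Mg]Br; iodine [I][I]
Why: Copper-catalysed anti-carbomagnesiation of the propargylic alkoxide puts methyl on C2 and magnesium on C3 inside a five-membered chelate, so iodinolysis with retention gives only the Z vinyl iodide (iodine cis to CH2OH).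

**Step 2**
Reactants: 3 (Z)-3-iodo-2-methylprop-2-en-1-ol
Product: 4 (Z)-3-iodo-2-methylprop-2-enal
Conditions: MnO2 (15 equiv), CH2Cl2, 23 °C, dark
Reagents that add atoms: none
Why: Neutral heterogeneous allylic oxidation gives the labile β-iodo enal without Z/E isomerisation; it is used directly.

**Step 3**
Reactants: 5 but-3-yn-2-ol (racemic)
Product: 7 (Z)-4-bromo-3-methylbut-3-en-2-ol (racemic), via cyclic alkenylmagnesium alkoxide 6 (not isolated)
Conditions: MeMgBr (2.5 equiv), CuI (10 mol%), THF, −10 → 23 °C; then NBS, −30 °C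
Reagents that add atoms: methylmagnesium bromide C[Mg]Br; N-bromosuccinimide O=C1CCC(=O)N1Br
Why: The same chelate-controlled anti-carbomagnesiation, with electrophilic bromination of the alkenyl–magnesium bond with retention, gives the Z vinyl bromide; the carbinol centre is removed in the next step.

**Step 4**
Reactants: 7 (Z)-4-bromo-3-methylbut-3-en-2-ol
Product: 8 (Z)-4-bromo-3-methylbut-3-en-2-one
Conditions: MnO2 (20 equiv), CH2Cl2, 23 °C, dark
Reagents that add atoms: none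
Why: Allylic oxidation under neutral conditions gives the methyl ketone with the Z bromoalkene intact.

**Step 5**
Reactants: 8 (Z)-4-bromo-3-methylbut-3-en-2-one; 4 (Z)-3-iodo-2-methylprop-2-enal
Product: 10 (1Z,5S,6Z)-1-bromo-5-hydroxy-7-iodo-2,6-dimethylhepta-1,6-dien-3-one, via diisopinocampheylboron enolate 9 (not isolated)
Conditions: (+)-Ipc2BCl (1.3 equiv), Et3N (1.5 equiv), Et2O, 0 °C; then 4, −78 → −20 °C; then MeOH, pH 7 buffer, H2O2, 0 °C
Reagents that add atoms: none
Why: Paterson-type boron aldol of a methyl ketone with only one enolisable site; the isopinocampheyl ligands direct the enolate to the Si face of the enal and set C1 as S, and the minor enantiomeric series is removed as a diastereomer after step 9.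

**Step 6**
Reactants: 10 (1Z,5S,6Z)-1-bromo-5-hydroxy-7-iodo-2,6-dimethylhepta-1,6-dien-3-one
Product: 11 (1Z,3S,5S,6Z)-1-bromo-7-iodo-2,6-dimethylhepta-1,6-diene-3,5-diol
Conditions: Me4NBH(OAc)3 (5 equiv), MeCN–AcOH (1:1), −30 °C
Reagents that add atoms: none
Why: Evans–Saksena reduction: the C1 alkoxy(diacetoxy)borohydride delivers hydride intramolecularly through a chair transition state, giving the 1,3-anti diol and setting C3 as S.

**Step 7**
Reactants: 11 (1Z,3S,5S,6Z)-1-bromo-7-iodo-2,6-dimethylhepta-1,6-diene-3,5-diol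
Product: 12 (1Z,3S,5S,6Z)-1-bromo-3,5-bis(tert-butyldimethylsilyloxy)-7-iodo-2,6-dimethylhepta-1,6-diene
Conditions: TBSOTf (2.5 equiv), 2,6-lutidine, CH2Cl2, −78 → 0 °C
Reagents that add atoms: tert-butyldimethylsilyl trifluoromethanesulfonate CC(C)(C)[Si](C)(C)OS(=O)(=O)C(F)(F)F
Why: Standard silylation of both secondary allylic alcohols; no stereocentre is touched.

**Step 8**
Reactants: 12 (1Z,3S,5S,6Z)-1-bromo-3,5-bis(tert-butyldimethylsilyloxy)-7-iodo-2,6-dimethylhepta-1,6-diene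
Product: 14 (2Z,4S,6S,7Z)-8-bromo-4,6-bis(tert-butyldimethylsilyloxy)-3,7-dimethylocta-2,7-dienal, via alkenyllithium 13 (not isolated)
Conditions: n-BuLi (1.05 equiv), Et2O, −78 °C, 15 min; then DMF, −78 → 0 °C
Reagents that add atoms: N,N-dimethylformamide CN(C)C=O
Why: Iodine–lithium exchange is far faster than bromine–lithium exchange at −78 °C and proceeds with retention, and immediate formylation in ether outruns 1,4-silyl migration, so only the C9 terminus becomes the Z enal (C8).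

**Step 9**
Reactants: 14 (2Z,4S,6S,7Z)-8-bromo-4,6-bis(tert-butyldimethylsilyloxy)-3,7-dimethylocta-2,7-dienal; 15 methyl propiolate
Product: 16 methyl (4R,5Z,7S,9S,10Z)-11-bromo-7,9-bis(tert-butyldimethylsilyloxy)-4-hydroxy-6,10-dimethylundeca-5,10-dien-2-ynoate
Conditions: (S,S)-ProPhenol (20 mol%), Me2Zn (3 equiv), Ph3PO (40 mol%), toluene, 0 °C
Reagents that add atoms: none
Why: Dinuclear zinc–ProPhenol alkynylation, for which enals are the best substrates, delivers the zinc alkynide to the Si face of the aldehyde and sets C8 as R under catalyst control.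

**Step 10**
Reactants: 16 methyl (4R,5Z,7S,9S,10Z)-11-bromo-7,9-bis(tert-butyldimethylsilyloxy)-4-hydroxy-6,10-dimethylundeca-5,10-dien-2-ynoate
Product: 18 methyl (2Z,4R,5Z,7S,9S,10Z)-11-bromo-7,9-bis(tert-butyldimethylsilyloxy)-4-hydroxy-2-iodo-6,10-dimethylundeca-2,5,10-trienoate, via cyclic alkenylalanate 17 (not isolated)
Conditions: NaAlH2(OCH2CH2OMe)2 (1.6 equiv), THF, −72 °C; then I2, −72 → −20 °C
Reagents that add atoms: iodine [I][I]
Why: Alkoxide-directed trans-hydroalumination puts hydride on C7 and aluminium on C11 cis to C8, and iodinolysis with retention gives the Z α-iodo enoate with C8 trans to the ester, so no butenolide can form.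

**Step 11**
Reactants: 18 methyl (2Z,4R,5Z,7S,9S,10Z)-11-bromo-7,9-bis(tert-butyldimethylsilyloxy)-4-hydroxy-2-iodo-6,10-dimethylundeca-2,5,10-trienoate
Product: 19 methyl (2Z,4R,5Z,7S,9S,10Z)-11-bromo-7,9-bis(tert-butyldimethylsilyloxy)-2-iodo-6,10-dimethyl-4-(triethylsilyloxy)undeca-2,5,10-trienoate
Conditions: TESCl (1.5 equiv), imidazole, CH2Cl2, 0 °C
Reagents that add atoms: chlorotriethylsilane CC[Si](CC)(CC)Cl
Why: Silylation gives a C8 ether that is inert to palladium, cannot lactonise later, and can be removed selectively in the presence of the two TBS ethers.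

**Step 12**
Reactants: 19 methyl (2Z,4R,5Z,7S,9S,10Z)-11-bromo-7,9-bis(tert-butyldimethylsilyloxy)-2-iodo-6,10-dimethyl-4-(triethylsilyloxy)undeca-2,5,10-trienoate
Product: 20 methyl (2E,4R,5Z,7S,9S,10Z)-7,9-bis(tert-butyldimethylsilyloxy)-12-hydroxy-2-(hydroxymethyl)-6,10-dimethyl-4-(triethylsilyloxy)dodeca-2,5,10-trienoate
Conditions: Bu3SnCH2OH (3 equiv), Pd(PPh3)4 (10 mol%), 1,4-dioxane, 60 °C then 100 °C
Reagents that add atoms: (tributylstannyl)methanol CCCC[Sn](CCCC)(CCCC)CO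
Why: Double Stille hydroxymethylation: oxidative addition of zerovalent palladium first into the α-iodo enoate and then, on heating, into the vinyl bromide, each with retention of alkene geometry, installs C13 and C6 as primary allylic alcohols.

**Step 13**
Reactants: 20 methyl (2E,4R,5Z,7S,9S,10Z)-7,9-bis(tert-butyldimethylsilyloxy)-12-hydroxy-2-(hydroxymethyl)-6,10-dimethyl-4-(triethylsilyloxy)dodeca-2,5,10-trienoate
Product: 21 methyl (2E,4R,5Z,7S,9S,10Z)-7,9-bis(tert-butyldimethylsilyloxy)-2-(hydroxymethyl)-6,10-dimethyl-12-oxo-4-(triethylsilyloxy)dodeca-2,5,10-trienoate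
Conditions: MnO2 (10 equiv), CH2Cl2, 0 → 23 °C, monitored
Reagents that add atoms: none
Why: MnO2 oxidises the electron-rich trisubstituted allylic alcohol (C6) much faster than the hydroxymethyl group on the electron-poor acrylate (C13), giving the Z enal chemoselectively under neutral conditions.

**Step 14**
Reactants: 21 methyl (2E,4R,5Z,7S,9S,10Z)-7,9-bis(tert-butyldimethylsilyloxy)-2-(hydroxymethyl)-6,10-dimethyl-12-oxo-4-(triethylsilyloxy)dodeca-2,5,10-trienoate
Product: 23 methyl (2Z,4R,5Z,7S,9S,10Z)-2-(bromomethyl)-7,9-bis(tert-butyldimethylsilyloxy)-6,10-dimethyl-12-oxo-4-(triethylsilyloxy)dodeca-2,5,10-trienoate, via allylic mesylate 22 (not isolated)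
Conditions: MsCl, Et3N, CH2Cl2, −30 °C; then LiBr, THF, −30 → 0 °C
Reagents that add atoms: lithium bromide [Li+].[Br-]
Why: Mesylation and bromide displacement give the thermodynamically preferred 2-(bromomethyl)alk-2-enoate with C8 cis to CH2Br, without touching the enal or silyl ethers.

**Step 15**
Reactants: 23 methyl (2Z,4R,5Z,7S,9S,10Z)-2-(bromomethyl)-7,9-bis(tert-butyldimethylsilyloxy)-6,10-dimethyl-12-oxo-4-(triethylsilyloxy)dodeca-2,5,10-trienoate
Product: 25 (1S,3S,6S,7S,8R)-1,3-bis(tert-butyldimethylsilyloxy)-8-(triethylsilyloxy)germacra-4Z,9Z,11(13)-trien-12,6-olide (cis-fused), via trimethylsilyl ether of the syn hydroxy ester 24 (not isolated)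
Conditions: CrCl2 (20 mol%), C2-symmetric 1,8-bis(4-isopropyl-4,5-dihydrooxazol-2-yl)-3,6-diphenylcarbazole (24 mol%, whichever enantiomer leads to the 6S,7S adduct), Mn powder (3 equiv), TMSCl (2 equiv), i-Pr2NEt (0.3 equiv), THF, 23 °C, 23 added over 14 h (final 2 mM); then citric acid, MeOH, 0 °C
Reagents that add atoms: none
Why: Proposed new method: a ligand-controlled chromium-catalysed macrocyclising 2-(alkoxycarbonyl)allylation–lactonisation in which CrCl2 bound to the tridentate carbazole-bis(oxazoline) reduces the allylic bromide in two one-electron steps to a σ-allyl complex of trivalent chromium whose central ester keeps C8 cis to the CH2–Cr terminus, so the tethered enal is attacked through C7 in a chair Zimmerman–Traxler transition state that gives the syn C6/C7 adduct (hence the cis lactone), the ligand blocking the Si face so that bonding occurs on the Re face of the aldehyde (6S, therefore 7S) with the C8 silyloxy group in the allyl plane and C9 on the attacked face (7,8-anti); TMSCl silylates the chromium alkoxide to give 24 and frees the metal, Mn powder returns it to divalent chromium, slow addition lets ring closure outrun oligomerisation, mild acid then unmasks the C6 hydroxyl which lactonises onto the ester, and the covalent C–Cr bond with a poor silyloxy leaving group at C8 disfavours 1,4-elimination; the closest known reactions are the stoichiometric CrCl2-mediated (Nozaki–Hiyama–Kishi type) cyclisation of ω-formyl 2-(alkoxycarbonyl)allyl bromides to ten-membered α-methylene lactones and the intermolecular chromium-catalysed enantioselective 2-(alkoxycarbonyl)allylation of aldehydes.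

**Step 16**
Reactants: 25 (1S,3S,6S,7S,8R)-1,3-bis(tert-butyldimethylsilyloxy)-8-(triethylsilyloxy)germacra-4Z,9Z,11(13)-trien-12,6-olide
Product: 26 (1S,3S,6S,7R,8R)-1,3-bis(tert-butyldimethylsilyloxy)-8-hydroxygermacra-4Z,9Z,11(13)-trien-12,6-olide (same geometry; the C7 descriptor changes only formally)
Conditions: HF·pyridine, pyridine, THF, 0 °C
Reagents that add atoms: none
Why: Buffered fluoride cleaves the triethylsilyl ether much faster than the two secondary TBS ethers, and the non-basic medium avoids translactonisation to O8.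

**Step 17**
Reactants: 26 (1S,3S,6S,7R,8R)-1,3-bis(tert-butyldimethylsilyloxy)-8-hydroxygermacra-4Z,9Z,11(13)-trien-12,6-olide; 27 angelic acid ((Z)-2-methylbut-2-enoic acid)
Product: 29 (1S,3S,6S,7S,8R)-8-angeloyloxy-1,3-bis(tert-butyldimethylsilyloxy)germacra-4Z,9Z,11(13)-trien-12,6-olide, via mixed anhydride 28 (not isolated)
Conditions: 27 (4 equiv), 2,4,6-trichlorobenzoyl chloride (4 equiv), Et3N (5 equiv), toluene, 23 °C; then 26, toluene, 75 °C
Reagents that add atoms: none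
Why: Yamaguchi esterification through the preformed mixed anhydride, run without a nucleophilic amine catalyst, acylates the hindered C8 alcohol with the less hindered angeloyl carbonyl and keeps the Z (angelate) geometry.

**Step 18**
Reactants: 29 (1S,3S,6S,7S,8R)-8-angeloyloxy-1,3-bis(tert-butyldimethylsilyloxy)germacra-4Z,9Z,11(13)-trien-12,6-olide
Product: 30 (1S,3S,6S,7S,8R)-8-angeloyloxy-1,3-dihydroxygermacra-4Z,9Z,11(13)-trien-12,6-olide (target CNP0152559.4)
Conditions: HF·pyridine, THF, 0 → 23 °C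
Reagents that add atoms: none
Why: Acidic fluoride removes both TBS ethers without base, so the α-methylene lactone, the angelate and all five stereocentres are untouched.

**Compound list**
1 | prop-2-yn-1-ol | C#CCO | starting material
2 | 4-methyl-2,5-dihydro-1,2-oxamagnesole (cyclic alkenylmagnesium alkoxide) | CC1=C[Mg]OC1 | intermediate
3 | (Z)-3-iodo-2-methylprop-2-en-1-ol | OC/C(C)=C\I | intermediate
4 | (Z)-3-iodo-2-methylprop-2-enal | O=C/C(C)=C\I | intermediate
5 | but-3-yn-2-ol (racemic) | CC(O)C#C | starting material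
6 | 4,5-dimethyl-2,5-dihydro-1,2-oxamagnesole (cyclic alkenylmagnesium alkoxide, racemic) | CC1=C[Mg]OC1C | intermediate
7 | (Z)-4-bromo-3-methylbut-3-en-2-ol (racemic) | CC(O)/C(C)=C\Br | intermediate
8 | (Z)-4-bromo-3-methylbut-3-en-2-one | CC(=O)/C(C)=C\Br | intermediate
9 | (Z)-4-bromo-3-methylbuta-1,3-dien-2-yl bis[(+)-isopinocampheyl]borinate (boron enolate of 8) | C=C(OB([C@H]1C[C@H]2C[C@@H]([C@@H]1C)C2(C)C)[C@H]1C[C@H]2C[C@@H]([C@@H]1C)C2(C)C)/C(C)=C\Br | intermediate
10 | (1Z,5S,6Z)-1-bromo-5-hydroxy-7-iodo-2,6-dimethylhepta-1,6-dien-3-one | Br/C=C(/C)C(=O)C[C@H](O)/C(C)=C\I | intermediate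
11 | (1Z,3S,5S,6Z)-1-bromo-7-iodo-2,6-dimethylhepta-1,6-diene-3,5-diol | Br/C=C(/C)[C@@H](O)C[C@H](O)/C(C)=C\I | intermediate
12 | (1Z,3S,5S,6Z)-1-bromo-3,5-bis(tert-butyldimethylsilyloxy)-7-iodo-2,6-dimethylhepta-1,6-diene | Br/C=C(/C)[C@@H](O[Si](C)(C)C(C)(C)C)C[C@H](O[Si](C)(C)C(C)(C)C)/C(C)=C\I | intermediate
13 | (1Z,3S,5S,6Z)-7-bromo-3,5-bis(tert-butyldimethylsilyloxy)-2,6-dimethylhepta-1,6-dien-1-yllithium | Br/C=C(/C)[C@@H](O[Si](C)(C)C(C)(C)C)C[C@H](O[Si](C)(C)C(C)(C)C)/C(C)=C\[Li] | intermediate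
14 | (2Z,4S,6S,7Z)-8-bromo-4,6-bis(tert-butyldimethylsilyloxy)-3,7-dimethylocta-2,7-dienal | Br/C=C(/C)[C@@H](O[Si](C)(C)C(C)(C)C)C[C@H](O[Si](C)(C)C(C)(C)C)/C(C)=C\C=O | intermediate
15 | methyl propiolate | C#CC(=O)OC | starting material
16 | methyl (4R,5Z,7S,9S,10Z)-11-bromo-7,9-bis(tert-butyldimethylsilyloxy)-4-hydroxy-6,10-dimethylundeca-5,10-dien-2-ynoate | Br/C=C(/C)[C@@H](O[Si](C)(C)C(C)(C)C)C[C@H](O[Si](C)(C)C(C)(C)C)/C(C)=C\[C@@H](O)C#CC(=O)OC | intermediate
17 | sodium cyclic alkenylalanate of 16 (five-membered ring O8–Al–C11=C7–C8, two 2-methoxyethoxy groups on aluminium) | Br/C=C(/C)[C@@H](O[Si](C)(C)C(C)(C)C)C[C@H](O[Si](C)(C)C(C)(C)C)/C(C)=C\[C@@H](O1)C=C(C(=O)OC)[Al-]1(OCCOC)OCCOC.[Na+] | intermediate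
18 | methyl (2Z,4R,5Z,7S,9S,10Z)-11-bromo-7,9-bis(tert-butyldimethylsilyloxy)-4-hydroxy-2-iodo-6,10-dimethylundeca-2,5,10-trienoate | Br/C=C(/C)[C@@H](O[Si](C)(C)C(C)(C)C)C[C@H](O[Si](C)(C)C(C)(C)C)/C(C)=C\[C@@H](O)/C=C(\I)C(=O)OC | intermediate
19 | methyl (2Z,4R,5Z,7S,9S,10Z)-11-bromo-7,9-bis(tert-butyldimethylsilyloxy)-2-iodo-6,10-dimethyl-4-(triethylsilyloxy)undeca-2,5,10-trienoate | Br/C=C(/C)[C@@H](O[Si](C)(C)C(C)(C)C)C[C@H](O[Si](C)(C)C(C)(C)C)/C(C)=C\[C@@H](O[Si](CC)(CC)CC)/C=C(\I)C(=O)OC | intermediate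
20 | methyl (2E,4R,5Z,7S,9S,10Z)-7,9-bis(tert-butyldimethylsilyloxy)-12-hydroxy-2-(hydroxymethyl)-6,10-dimethyl-4-(triethylsilyloxy)dodeca-2,5,10-trienoate | OC/C=C(/C)[C@@H](O[Si](C)(C)C(C)(C)C)C[C@H](O[Si](C)(C)C(C)(C)C)/C(C)=C\[C@@H](O[Si](CC)(CC)CC)/C=C(\CO)C(=O)OC | intermediate
21 | methyl (2E,4R,5Z,7S,9S,10Z)-7,9-bis(tert-butyldimethylsilyloxy)-2-(hydroxymethyl)-6,10-dimethyl-12-oxo-4-(triethylsilyloxy)dodeca-2,5,10-trienoate | O=C/C=C(/C)[C@@H](O[Si](C)(C)C(C)(C)C)C[C@H](O[Si](C)(C)C(C)(C)C)/C(C)=C\[C@@H](O[Si](CC)(CC)CC)/C=C(\CO)C(=O)OC | intermediate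
22 | methyl (2E,4R,5Z,7S,9S,10Z)-7,9-bis(tert-butyldimethylsilyloxy)-2-[(methanesulfonyloxy)methyl]-6,10-dimethyl-12-oxo-4-(triethylsilyloxy)dodeca-2,5,10-trienoate | O=C/C=C(/C)[C@@H](O[Si](C)(C)C(C)(C)C)C[C@H](O[Si](C)(C)C(C)(C)C)/C(C)=C\[C@@H](O[Si](CC)(CC)CC)/C=C(\COS(C)(=O)=O)C(=O)OC | intermediate
23 | methyl (2Z,4R,5Z,7S,9S,10Z)-2-(bromomethyl)-7,9-bis(tert-butyldimethylsilyloxy)-6,10-dimethyl-12-oxo-4-(triethylsilyloxy)dodeca-2,5,10-trienoate | O=C/C=C(/C)[C@@H](O[Si](C)(C)C(C)(C)C)C[C@H](O[Si](C)(C)C(C)(C)C)/C(C)=C\[C@@H](O[Si](CC)(CC)CC)/C=C(\CBr)C(=O)OC | intermediate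
24 | methyl 2-substituted acrylate on the closed ten-membered carbocycle: (1S,3S,6S,7S,8R), 4Z,9Z, C6–OSiMe3, C8–OSiEt3, C1 and C3–OTBS (syn C6/C7 adduct before lactonisation) | C[Si](C)(C)O[C@H]1/C=C(/C)[C@@H](O[Si](C)(C)C(C)(C)C)C[C@H](O[Si](C)(C)C(C)(C)C)/C(C)=C\[C@@H](O[Si](CC)(CC)CC)[C@H]1C(=C)C(=O)OC | intermediate
25 | (1S,3S,6S,7S,8R)-1,3-bis(tert-butyldimethylsilyloxy)-8-(triethylsilyloxy)germacra-4Z,9Z,11(13)-trien-12,6-olide | C=C1C(=O)O[C@H]2/C=C(/C)[C@@H](O[Si](C)(C)C(C)(C)C)C[C@H](O[Si](C)(C)C(C)(C)C)/C(C)=C\[C@@H](O[Si](CC)(CC)CC)[C@@H]12 | intermediate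
26 | (1S,3S,6S,7R,8R)-1,3-bis(tert-butyldimethylsilyloxy)-8-hydroxygermacra-4Z,9Z,11(13)-trien-12,6-olide | C=C1C(=O)O[C@H]2/C=C(/C)[C@@H](O[Si](C)(C)C(C)(C)C)C[C@H](O[Si](C)(C)C(C)(C)C)/C(C)=C\[C@@H](O)[C@@H]12 | intermediate
27 | angelic acid ((Z)-2-methylbut-2-enoic acid) | C/C=C(/C)C(=O)O | starting material
28 | angelic 2,4,6-trichlorobenzoic anhydride | C/C=C(/C)C(=O)OC(=O)c1c(Cl)cc(Cl)cc1Cl | intermediate
29 | (1S,3S,6S,7S,8R)-8-angeloyloxy-1,3-bis(tert-butyldimethylsilyloxy)germacra-4Z,9Z,11(13)-trien-12,6-olide | C=C1C(=O)O[C@H]2/C=C(/C)[C@@H](O[Si](C)(C)C(C)(C)C)C[C@H](O[Si](C)(C)C(C)(C)C)/C(C)=C\[C@@H](OC(=O)/C(C)=C\C)[C@@H]12 | intermediate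
30 | (1S,3S,6S,7S,8R)-8-angeloyloxy-1,3-dihydroxygermacra-4Z,9Z,11(13)-trien-12,6-olide | C=C1C(=O)O[C@H]2/C=C(/C)[C@@H](O)C[C@H](O)/C(C)=C\[C@@H](OC(=O)/C(C)=C\C)[C@@H]12 | target

**Totals**
Total steps: 18. Longest linear sequence: 16 steps (1, 2, 5–18; steps 3 and 4 are a two-step branch that joins at step 5).

**Three steps most likely to fail**

Step 15 (the proposed new macrocyclisation). Risks are oligomerisation, an unfavourable substrate bias from C8, and slow catalyst turnover at high dilution.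

Step 13 (chemoselective oxidation of the C6 alcohol in diol 20). Risks are competing oxidation at C13 and Z/E drift of the enal on long exposure. The fallback distinguishes the two carbons at the coupling stage instead of by oxidation rate. It sets out from 19: Stille coupling at 45 °C with tributyl[(4-methoxybenzyloxy)methyl]stannane (Pd(PPh3)4) reacts only at the α-iodo enoate and gives methyl (2E,4R,5Z,7S,9S,10Z)-11-bromo-7,9-bis(tert-butyldimethylsilyloxy)-2-[(4-methoxybenzyloxy)methyl]-6,10-dimethyl-4-(triethylsilyloxy)undeca-2,5,10-trienoate F1. A second Stille coupling with Bu3SnCH2OH at 100 °C converts the vinyl bromide into methyl (2E,4R,5Z,7S,9S,10Z)-7,9-bis(tert-butyldimethylsilyloxy)-12-hydroxy-2-[(4-methoxybenzyloxy)methyl]-6,10-dimethyl-4-(triethylsilyloxy)dodeca-2,5,10-trienoate F2. MnO2 then oxidises the only free alcohol to methyl (2E,4R,5Z,7S,9S,10Z)-7,9-bis(tert-butyldimethylsilyloxy)-2-[(4-methoxybenzyloxy)methyl]-6,10-dimethyl-12-oxo-4-(triethylsilyloxy)dodeca-2,5,10-trienoate F3, and DDQ in CH2Cl2 with pH 7 buffer at 0 °C removes the 4-methoxybenzyl group. The sequence comes back to the route at 21.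

Step 17 (angeloylation of the hindered C8 alcohol next to the lactone). Risks are angelate-to-tiglate isomerisation, slow acylation, and translactonisation to O8 under basic conditions. The fallback builds the Z double bond after acylation. It sets out from 26: Steglich esterification (DCC, DMAP, CH2Cl2, 0 °C) with 2-[bis(2,2,2-trifluoroethoxy)phosphoryl]propanoic acid gives (1S,3S,6S,7S,8R)-8-{2-[bis(2,2,2-trifluoroethoxy)phosphoryl]propanoyloxy}-1,3-bis(tert-butyldimethylsilyloxy)germacra-4Z,9Z,11(13)-trien-12,6-olide F4 as a mixture of phosphonate epimers. Still–Gennari olefination (KN(SiMe3)2, 18-crown-6, THF, −78 °C, then acetaldehyde) then forms the Z-configured 2-methylbut-2-enoate. The sequence comes back to the route at 29.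

**Further compounds**
F1 | step 13 | methyl (2E,4R,5Z,7S,9S,10Z)-11-bromo-7,9-bis(tert-butyldimethylsilyloxy)-2-[(4-methoxybenzyloxy)methyl]-6,10-dimethyl-4-(triethylsilyloxy)undeca-2,5,10-trienoate | Br/C=C(/C)[C@@H](O[Si](C)(C)C(C)(C)C)C[C@H](O[Si](C)(C)C(C)(C)C)/C(C)=C\[C@@H](O[Si](CC)(CC)CC)/C=C(\COCc1ccc(OC)cc1)C(=O)OC
F2 | step 13 | methyl (2E,4R,5Z,7S,9S,10Z)-7,9-bis(tert-butyldimethylsilyloxy)-12-hydroxy-2-[(4-methoxybenzyloxy)methyl]-6,10-dimethyl-4-(triethylsilyloxy)dodeca-2,5,10-trienoate | OC/C=C(/C)[C@@H](O[Si](C)(C)C(C)(C)C)C[C@H](O[Si](C)(C)C(C)(C)C)/C(C)=C\[C@@H](O[Si](CC)(CC)CC)/C=C(\COCc1ccc(OC)cc1)C(=O)OC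
F3 | step 13 | methyl (2E,4R,5Z,7S,9S,10Z)-7,9-bis(tert-butyldimethylsilyloxy)-2-[(4-methoxybenzyloxy)methyl]-6,10-dimethyl-12-oxo-4-(triethylsilyloxy)dodeca-2,5,10-trienoate | O=C/C=C(/C)[C@@H](O[Si](C)(C)C(C)(C)C)C[C@H](O[Si](C)(C)C(C)(C)C)/C(C)=C\[C@@H](O[Si](CC)(CC)CC)/C=C(\COCc1ccc(OC)cc1)C(=O)OC
F4 | step 17 | (1S,3S,6S,7S,8R)-8-{2-[bis(2,2,2-trifluoroethoxy)phosphoryl]propanoyloxy}-1,3-bis(tert-butyldimethylsilyloxy)germacra-4Z,9Z,11(13)-trien-12,6-olide (both phosphonate epimers) | C=C1C(=O)O[C@H]2/C=C(/C)[C@@H](O[Si](C)(C)C(C)(C)C)C[C@H](O[Si](C)(C)C(C)(C)C)/C(C)=C\[C@@H](OC(=O)C(C)P(=O)(OCC(F)(F)F)OCC(F)(F)F)[C@@H]12
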